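**Assumption:** the SMILES is taken as the authoritative structure, so the aroyl group is 3,5-dihydroxy-4-prenylbenzoyl and the ring, numbered C1(Me)=C2–C3(aryl)–C4(aroyl)–C5(aryl)–C6, is (3S,4R,5S) with 3,4-cis and 4,5-trans.

## Retrosynthetic overview

1. Kuwanon J ⇐ its octaacetate (global deacetylation) ⇐ late chalcone assembly on a methyl ketone (aldol addition, then elimination).
2. Cyclohexene core ⇐ [3,3] (Claisen) shift of a 2-styryl-3,4-dihydro-2H-pyran; the C3–C4 bond and both of its stereocentres are traced back to one C–O bond.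
3. Dihydropyran (formed first; the cyclohexene is the second and only other ring formed) ⇐ enantioselective oxa-[4+2] of a prenylated chalcone tetraacetate (1-oxadiene) with the isopropenyl alkene of an aryl diene.
4. Chalcone ⇐ 4-bromo-3,5-dihydroxybenzoic acid + 2,4-dihydroxybenzaldehyde + prenylstannane; diene ⇐ 2,4-dihydroxyacetophenone + isoprene.
5. Acetates on all phenols throughout: stable to strong acid, they deactivate the arenes towards cationic side reactions, and they come off under mild methanolysis.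

## Route

Step 1
Reactants: 1 2,4-dihydroxybenzaldehyde
Product: 2 2,4-diacetoxybenzaldehyde
Conditions: Ac2O, pyridine, DMAP (cat.), CH2Cl2, 0 °C to 25 °C
Reagents that add atoms: acetic anhydride, CC(=O)OC(C)=O
Why: DMAP-catalysed O-acetylation (nucleophilic acyl substitution) caps both phenols, the hydrogen-bonded 2-OH included; no stereocentre.

Step 2
Reactants: 3 4-bromo-3,5-dihydroxybenzoic acid
Product: 4 3,5-diacetoxy-4-bromobenzoic acid
Conditions: Ac2O, pyridine, 25 °C; then H2O/THF, dilute HCl work-up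
Reagents that add atoms: acetic anhydride, CC(=O)OC(C)=O
Why: O-acetylation of both phenols; the mixed anhydride at the acid is hydrolysed back on aqueous work-up; no stereocentre.

Step 3
Reactants: 4 3,5-diacetoxy-4-bromobenzoic acid
Product: 6 3,5-diacetoxy-4-bromoacetophenone, via acid chloride 5 (not isolated)
Conditions: (COCl)2, DMF (cat.), CH2Cl2, 0 °C to 25 °C, evaporate; then MeMgBr (1.05 equiv), Fe(acac)3 (3 mol%), THF, −78 °C
Reagents that add atoms: methylmagnesium bromide, C[Mg]Br
Why: Acid chloride formation followed by iron-catalysed Grignard acylation, which at −78 °C is far faster than attack on aryl acetates, the aryl bromide or the product ketone.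

Step 4
Reactants: 6 3,5-diacetoxy-4-bromoacetophenone; 2 2,4-diacetoxybenzaldehyde
Product: 7 (E)-1-(3,5-diacetoxy-4-bromophenyl)-3-(2,4-diacetoxyphenyl)prop-2-en-1-one
Conditions: BF3·OEt2 (0.5 equiv), 1,4-dioxane, 25 °C
Reagents that add atoms: none
Why: Acid-mediated Claisen–Schmidt (crossed aldol) condensation leaves aryl acetates intact, unlike hydroxide conditions, and gives the thermodynamic E-enone; no acid-sensitive alkene is present yet.

Step 5
Reactants: 7 (E)-1-(3,5-diacetoxy-4-bromophenyl)-3-(2,4-diacetoxyphenyl)prop-2-en-1-one; 8 tributyl(3-methylbut-2-enyl)stannane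
Product: 9 (E)-1-[3,5-diacetoxy-4-(3-methylbut-2-enyl)phenyl]-3-(2,4-diacetoxyphenyl)prop-2-en-1-one
Conditions: Pd(PPh3)4 (5 mol%), DMF, 95 °C
Reagents that add atoms: none
Why: Stille coupling under neutral conditions on an aryl bromide activated by the para acyl group; the prenyl group is transferred mainly through its α-carbon and the acetates and enone are untouched.

Step 6
Reactants: 10 2,4-dihydroxyacetophenone
Product: 11 2,4-dihydroxy-3-iodoacetophenone
Conditions: I2 (0.4 equiv), HIO3 (0.2 equiv), EtOH/H2O, 35 °C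
Reagents that add atoms: iodine, II; iodic acid, OI(=O)=O
Why: Electrophilic aromatic iodination at C3, the position activated by both flanking hydroxyls; no stereocentre.

Step 7
Reactants: 11 2,4-dihydroxy-3-iodoacetophenone
Product: 12 2,4-diacetoxy-3-iodoacetophenone
Conditions: Ac2O, pyridine, DMAP (cat.), CH2Cl2, 25 °C to 40 °C
Reagents that add atoms: acetic anhydride, CC(=O)OC(C)=O
Why: DMAP-catalysed O-acetylation of both phenols, including the hindered hydrogen-bonded 2-OH; this blocks acid-induced chromene formation later.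

Step 8
Reactants: 12 2,4-diacetoxy-3-iodoacetophenone; 13 isoprene
Product: 14 2,4-diacetoxy-3-[(E)-3-methylbuta-1,3-dienyl]acetophenone
Conditions: Pd(OAc)2 (5 mol%), P(o-tol)3 (10 mol%), KOAc (2 equiv), Bu4NBr, isoprene (5 equiv), DMA, 85 °C, sealed tube
Reagents that add atoms: none
Why: Mizoroki–Heck arylation of isoprene at its unsubstituted vinyl terminus, with syn β-hydride elimination giving the E-1-aryl diene; acetate is a base that cannot cleave the aryl acetates.

Step 9
Reactants: 9 (E)-1-[3,5-diacetoxy-4-(3-methylbut-2-enyl)phenyl]-3-(2,4-diacetoxyphenyl)prop-2-en-1-one; 14 2,4-diacetoxy-3-[(E)-3-methylbuta-1,3-dienyl]acetophenone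
Product: 16 (3S,4R,5S)-cyclohexenyl aryl ketone hexaacetate, via hetero-Diels–Alder dihydropyran 15 (not isolated)
Conditions: chiral IDPi (5 mol%, of the sense that gives (2S,4S)-15; imidodiphosphorimidate Brønsted acid from two homochiral 3,3'-bis[3,5-bis(trifluoromethyl)phenyl]-BINOL units, N-triflyl on both phosphorus atoms), 14 (1.3 equiv), CHCl3, 5 Å MS, −40 °C, 48 h; then 25 °C, 12 h; Et3N quench
Reagents that add atoms: none
Why: Proposed new method: a catalytic enantioselective inverse-electron-demand oxa-Diels–Alder reaction in which the non-chelating chalcone 9, protonated inside the confined chiral IDPi anion, is the 1-oxadiene and the 1,1-disubstituted terminal alkene of 14 is the 2π partner; the CH2 terminus adds to the Si face of Cβ while the carbonyl oxygen closes onto the tertiary allylic carbon (the new C–O bond, styryl group endo), giving the 2,4-cis dihydropyran 15 and setting the future C5 centre (S) and the C–O centre (S); the same acid then accelerates a suprafacial [3,3] Claisen shift of the allyl vinyl ether in 15 through the boat transition state forced by the ring, which passes the C–O chirality on to C3 and C4 and can only give the 3,4-cis, 4,5-trans ketone 16; the closest known chemistry is the chiral-acid-catalysed oxa-Diels–Alder reaction of chelating β,γ-unsaturated α-ketoesters or ortho-quinone methides with olefins and cyclopentadiene, together with the Claisen relay between 2-vinyl-dihydropyrans and 4-acylcyclohexenes, neither shown for a simple chalcone with an acyclic aryl diene.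

Step 10
Reactants: 16 (3S,4R,5S)-cyclohexenyl aryl ketone hexaacetate; 2 2,4-diacetoxybenzaldehyde
Product: 19 β-hydroxy ketone (aldol adduct; both carbinol epimers), via boron enolate 17 (not isolated), via boron aldolate 18 (not isolated)
Conditions: Cy2BCl (1.3 equiv), Et3N (1.5 equiv), CH2Cl2, −78 °C to 0 °C; then 2 (1.5 equiv), −78 °C to −20 °C; MeOH, pH 7 buffer (no peroxide)
Reagents that add atoms: none
Why: Boron-mediated aldol addition: soft enolisation touches only the methyl ketone (the C4–H next to the other ketone is tertiary and shielded, so C4 is not epimerised), boron enolates do not attack aryl acetates, and the uncontrolled carbinol centre is removed in step 11.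

Step 11
Reactants: 19 β-hydroxy ketone (aldol adduct)
Product: 21 kuwanon J octaacetate, via β-acetoxy ketone 20 (not isolated)
Conditions: Ac2O (3 equiv), Et3N, DMAP (cat.), CH2Cl2, 0 °C; then DBU (1.5 equiv), 0 °C to 25 °C
Reagents that add atoms: none
Why: Acetylation of the carbinol (and re-acetylation of any phenol freed by acyl migration) followed by E1cB elimination gives the conjugated E-chalcone; the three ring stereocentres are not involved.

Step 12
Reactants: 21 kuwanon J octaacetate
Product: 22 kuwanon J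
Conditions: K2CO3 (0.5 equiv), degassed MeOH, 0 °C to 25 °C, argon; then pH 5 buffer
Reagents that add atoms: none
Why: Base-catalysed transesterification (methanolysis) of the eight aryl acetates is fast at 0 °C, so the prenyl group, the chalcone and the epimerisable C4 centre survive.

## Compound list

1 | 2,4-dihydroxybenzaldehyde | O=Cc1ccc(O)cc1O | starting material
2 | 2,4-diacetoxybenzaldehyde | CC(=O)Oc1ccc(C=O)c(OC(C)=O)c1 | intermediate
3 | 4-bromo-3,5-dihydroxybenzoic acid | OC(=O)c1cc(O)c(Br)c(O)c1 | starting material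
4 | 3,5-diacetoxy-4-bromobenzoic acid | OC(=O)c1cc(OC(C)=O)c(Br)c(OC(C)=O)c1 | intermediate
5 | 3,5-diacetoxy-4-bromobenzoyl chloride | ClC(=O)c1cc(OC(C)=O)c(Br)c(OC(C)=O)c1 | intermediate
6 | 3,5-diacetoxy-4-bromoacetophenone | CC(=O)c1cc(OC(C)=O)c(Br)c(OC(C)=O)c1 | intermediate
7 | (E)-1-(3,5-diacetoxy-4-bromophenyl)-3-(2,4-diacetoxyphenyl)prop-2-en-1-one | CC(=O)Oc1ccc(/C=C/C(=O)c2cc(OC(C)=O)c(Br)c(OC(C)=O)c2)c(OC(C)=O)c1 | intermediate
8 | tributyl(3-methylbut-2-enyl)stannane | CCCC[Sn](CCCC)(CCCC)CC=C(C)C | starting material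
9 | (E)-1-[3,5-diacetoxy-4-(3-methylbut-2-enyl)phenyl]-3-(2,4-diacetoxyphenyl)prop-2-en-1-one | CC(C)=CCc1c(OC(C)=O)cc(C(=O)/C=C/c2ccc(OC(C)=O)cc2OC(C)=O)cc1OC(C)=O | intermediate
10 | 2,4-dihydroxyacetophenone | CC(=O)c1ccc(O)cc1O | starting material
11 | 2,4-dihydroxy-3-iodoacetophenone | CC(=O)c1ccc(O)c(I)c1O | intermediate
12 | 2,4-diacetoxy-3-iodoacetophenone | CC(=O)c1ccc(OC(C)=O)c(I)c1OC(C)=O | intermediate
13 | isoprene (2-methylbuta-1,3-diene) | CC(=C)C=C | starting material
14 | 2,4-diacetoxy-3-[(E)-3-methylbuta-1,3-dienyl]acetophenone | CC(=O)c1ccc(OC(C)=O)c(/C=C/C(C)=C)c1OC(C)=O | intermediate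
15 | (2S,4S)-2-[(E)-2-(3-acetyl-2,6-diacetoxyphenyl)ethenyl]-4-(2,4-diacetoxyphenyl)-6-[3,5-diacetoxy-4-(3-methylbut-2-enyl)phenyl]-2-methyl-3,4-dihydro-2H-pyran (2-styryl and 4-aryl cis) | CC(=O)c1ccc(OC(C)=O)c(/C=C/[C@]2(C)C[C@H](c3ccc(OC(C)=O)cc3OC(C)=O)C=C(c3cc(OC(C)=O)c(CC=C(C)C)c(OC(C)=O)c3)O2)c1OC(C)=O | intermediate
16 | (3S,4R,5S)-[3-(3-acetyl-2,6-diacetoxyphenyl)-5-(2,4-diacetoxyphenyl)-1-methylcyclohex-1-en-4-yl] [3,5-diacetoxy-4-(3-methylbut-2-enyl)phenyl] ketone (3,4-cis, 4,5-trans) | CC(C)=CCc1c(OC(C)=O)cc(C(=O)[C@H]2[C@@H](c3c(OC(C)=O)ccc(C(C)=O)c3OC(C)=O)C=C(C)C[C@@H]2c2ccc(OC(C)=O)cc2OC(C)=O)cc1OC(C)=O | intermediate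
17 | dicyclohexylboron enolate of the methyl ketone of 16 | CC(C)=CCc1c(OC(C)=O)cc(C(=O)[C@H]2[C@@H](c3c(OC(C)=O)ccc(C(=C)OB(C4CCCCC4)C4CCCCC4)c3OC(C)=O)C=C(C)C[C@@H]2c2ccc(OC(C)=O)cc2OC(C)=O)cc1OC(C)=O | intermediate
18 | dicyclohexylboron aldolate (both carbinol epimers) | CC(C)=CCc1c(OC(C)=O)cc(C(=O)[C@H]2[C@@H](c3c(OC(C)=O)ccc(C(=O)CC(OB(C4CCCCC4)C4CCCCC4)c4ccc(OC(C)=O)cc4OC(C)=O)c3OC(C)=O)C=C(C)C[C@@H]2c2ccc(OC(C)=O)cc2OC(C)=O)cc1OC(C)=O | intermediate
19 | β-hydroxy ketone: 16 with its acetyl group extended to C(=O)CH2CH(OH)(2,4-diacetoxyphenyl), both carbinol epimers | CC(C)=CCc1c(OC(C)=O)cc(C(=O)[C@H]2[C@@H](c3c(OC(C)=O)ccc(C(=O)CC(O)c4ccc(OC(C)=O)cc4OC(C)=O)c3OC(C)=O)C=C(C)C[C@@H]2c2ccc(OC(C)=O)cc2OC(C)=O)cc1OC(C)=O | intermediate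
20 | β-acetoxy ketone (acetate of 19, both epimers) | CC(C)=CCc1c(OC(C)=O)cc(C(=O)[C@H]2[C@@H](c3c(OC(C)=O)ccc(C(=O)CC(OC(C)=O)c4ccc(OC(C)=O)cc4OC(C)=O)c3OC(C)=O)C=C(C)C[C@@H]2c2ccc(OC(C)=O)cc2OC(C)=O)cc1OC(C)=O | intermediate
21 | kuwanon J octaacetate, (3S,4R,5S), E-chalcone | CC(C)=CCc1c(OC(C)=O)cc(C(=O)[C@H]2[C@@H](c3c(OC(C)=O)ccc(C(=O)/C=C/c4ccc(OC(C)=O)cc4OC(C)=O)c3OC(C)=O)C=C(C)C[C@@H]2c2ccc(OC(C)=O)cc2OC(C)=O)cc1OC(C)=O | intermediate
22 | kuwanon J, (3S,4R,5S) | CC(C)=CCc1c(O)cc(C(=O)[C@H]2[C@@H](c3c(O)ccc(C(=O)/C=C/c4ccc(O)cc4O)c3O)C=C(C)C[C@@H]2c2ccc(O)cc2O)cc1O | target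

## Step count and risks

Total steps: 12. Longest linear sequence: 8 (steps 2, 3, 4, 5, 9, 10, 11, 12, from 3 to 22).

Most likely to fail, first: step 9, the proposed oxa-Diels–Alder/Claisen relay. The diene may oligomerise under the acid, a direct or stepwise carbo-cycloaddition may leak exo isomer, the prenyl alkene of 9 may compete as a weaker 2π partner, and the level of induction is unproven; the catalyst enantiomer that delivers 16 is fixed in a first screen. The fallback uses known chemistry and sets out from 9 and 14: an uncatalysed thermal Diels–Alder reaction (toluene, BHT, 160 °C, sealed tube) gives racemic endo adduct, that is 16 and its mirror image, the enantiomeric endo adduct F1, besides the all-trans exo adduct F2 and the enantiomeric exo adduct F3. Silica chromatography removes the exo pair and preparative HPLC on a chiral stationary phase gives 16, where the route is rejoined.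

Second: step 8, the Heck reaction with isoprene. Arylation at the methyl-bearing alkene, trapping of the allylpalladium intermediate and slow insertion of the di-ortho-substituted iodide can lower yield and isomer purity. The fallback sets out from 12 and replaces the insertion chemistry by a Suzuki–Miyaura coupling (Pd(OAc)2, SPhos, anhydrous CsF, dioxane, 80 °C) with the preformed dienyl nucleophile (E)-2-(3-methylbuta-1,3-dienyl)-4,4,5,5-tetramethyl-1,3,2-dioxaborolane F4. F4 is made in one operation from 2-methylbut-1-en-3-yne and pinacolborane with Cp2Zr(H)Cl as catalyst. The coupling returns to the route at 14.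

Third: step 5, the prenyl Stille coupling. The bromide is flanked by two acetoxy groups, and some coupling through the γ-carbon (reverse prenyl) is possible. The fallback sets out from 7: Stille coupling with allyltributylstannane (Pd(PPh3)4, DMF, 90 °C), which has no α/γ ambiguity, gives the allyl chalcone (E)-1-(4-allyl-3,5-diacetoxyphenyl)-3-(2,4-diacetoxyphenyl)prop-2-en-1-one F5. Olefin cross-metathesis of F5 with excess 2-methylbut-2-ene using the second-generation Grubbs catalyst (H2IMes)(PCy3)Cl2Ru=CHPh (CH2Cl2, 40 °C) converts allyl to prenyl and returns to the route at 9; the electron-poor chalcone alkene does not take part.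

## Further compounds

F1 | step 9 | (3R,4S,5R)-enantiomer of 16 | CC(C)=CCc1c(OC(C)=O)cc(C(=O)[C@@H]2[C@H](c3c(OC(C)=O)ccc(C(C)=O)c3OC(C)=O)C=C(C)C[C@H]2c2ccc(OC(C)=O)cc2OC(C)=O)cc1OC(C)=O
F2 | step 9 | (3R,4R,5S) all-trans exo diastereomer of 16 | CC(C)=CCc1c(OC(C)=O)cc(C(=O)[C@H]2[C@H](c3c(OC(C)=O)ccc(C(C)=O)c3OC(C)=O)C=C(C)C[C@@H]2c2ccc(OC(C)=O)cc2OC(C)=O)cc1OC(C)=O
F3 | step 9 | (3S,4S,5R) all-trans exo diastereomer of 16 (enantiomer of F2) | CC(C)=CCc1c(OC(C)=O)cc(C(=O)[C@@H]2[C@@H](c3c(OC(C)=O)ccc(C(C)=O)c3OC(C)=O)C=C(C)C[C@H]2c2ccc(OC(C)=O)cc2OC(C)=O)cc1OC(C)=O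
F4 | step 8 | (E)-2-(3-methylbuta-1,3-dienyl)-4,4,5,5-tetramethyl-1,3,2-dioxaborolane | CC(=C)/C=C/B1OC(C)(C)C(C)(C)O1
F5 | step 5 | (E)-1-(4-allyl-3,5-diacetoxyphenyl)-3-(2,4-diacetoxyphenyl)prop-2-en-1-one | C=CCc1c(OC(C)=O)cc(C(=O)/C=C/c2ccc(OC(C)=O)cc2OC(C)=O)cc1OC(C)=O
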